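**Plan**

- Retrosynthesis: cut the C4'–Br bond of ring B first, then the O–CH3 bond, then the C2–Br and C4–Br bonds of ring A. This leaves 2-(2-bromophenoxy)phenol. Last, cut the C2'–Br bond and rejoin C2' to the oxygen on C1 of ring A.
- Enabling feature: ring A carries oxygen on the adjacent carbons C1 and C6, and ring B carries bromine on C2', ortho to the ether oxygen on C1'. An O(C1)–C2' bond in place of that bromine gives the central six-membered ring of dibenzo-p-dioxin, whose four aryl C–O bonds are equivalent.
- Forward order: both benzene rings and the diaryl ether link are bought together and no ring is formed. The dioxin ring is opened reductively and the aryllithium is capped with bromine (step 1). Ring A is dibrominated under control of the free hydroxyl (step 2), the hydroxyl is methylated (step 3), and ring B is brominated para to the ether oxygen (step 4).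
- Stereochemistry: the target is achiral, so nothing has to be set.

Key step: step 1

Remark on the chemistry: ring A is numbered as the anisole (C1 OMe, C2 and C4 Br, C6 OAr) and ring B as the phenoxy ring (C1' O, C2' and C4' Br); unsubstituted dibenzo-p-dioxin is taken to be a purchasable catalogue compound.

**Route**

Step 1
Reactants: 1 dibenzo-p-dioxin; 2 1,2-dibromoethane
Product: 4 2-(2-bromophenoxy)phenol, via lithium 2-(2-lithiophenoxy)phenolate 3 (not isolated)
Conditions: Li powder (2.2 equiv), 4,4'-di-tert-butylbiphenyl (DTBB, 5 mol%), THF, −78 → 0 °C; solution filtered by cannula into BrCH2CH2Br (2.5 equiv), THF, −78 °C → rt; then 1 M HCl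
Reagents that add atoms: 1,2-dibromoethane, BrCCBr
Why: Lithium reduces DTBB to its radical anion, which passes an electron to 1; the radical anion of 1 breaks one aryl C–O bond and a second electron transfer gives the aryllithium/lithium phenoxide 3. The carbanion of 3 then attacks a bromine of 1,2-dibromoethane, which collapses to ethene and LiBr, so the C2'–Br bond forms while the phenoxide stays untouched until the acid work-up frees the ring A hydroxyl. The closest known reaction type is the arene-catalysed reductive lithiation of dibenzo-fused chalcogen heterocycles with electrophile capture of the ring-opened dianion, joined to the standard bromination of aryllithiums with 1,2-dibromoethane. No ring is closed (the six-membered dioxin ring is opened) and no stereocentre is formed. Site selectivity is not an issue because the four aryl C–O bonds of 1 are equivalent by symmetry; what the step needs is a single cleavage, and the double negative charge of 3, the limited amount of lithium and the low temperature should secure it. Removing leftover metal before the inverse addition keeps the new C–Br bond from being reduced again.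

Step 2
Reactants: 4 2-(2-bromophenoxy)phenol; 5 bromine
Product: 6 2,4-dibromo-6-(2-bromophenoxy)phenol
Conditions: Br2 (2.05 equiv), AcOH, 10 °C → rt
Reagents that add atoms: bromine, BrBr
Why: This is an electrophilic aromatic bromination of a phenol, in which the free hydroxyl is by far the strongest donor and should steer the two equivalents of bromine to its para position (C4) and its only free ortho position (C2), while ring B, deactivated by its own bromine, should not react with Br2 in acetic acid at room temperature.

Step 3
Reactants: 6 2,4-dibromo-6-(2-bromophenoxy)phenol; 7 iodomethane
Product: 8 1,5-dibromo-3-(2-bromophenoxy)-2-methoxybenzene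
Conditions: MeI (1.5 equiv), K2CO3 (2 equiv), DMF, rt → 40 °C
Reagents that add atoms: iodomethane, CI
Why: This is a Williamson O-methylation (SN2 attack of the phenoxide on iodomethane); the acidic dibromophenol is fully deprotonated by K2CO3 and the dipolar solvent makes up for the hindrance of the two ortho substituents, and capping the hydroxyl now protects ring A from ipso attack and oxidation in the Lewis-acid bromination that follows.

Step 4
Reactants: 8 1,5-dibromo-3-(2-bromophenoxy)-2-methoxybenzene; 5 bromine
Product: 9 1,5-dibromo-3-(2,4-dibromophenoxy)-2-methoxybenzene (target)
Conditions: Br2 (1.1 equiv), FeBr3 (5 mol%), CH2Cl2, 0 °C → rt, dark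
Reagents that add atoms: bromine, BrBr
Why: This is an FeBr3-catalysed electrophilic aromatic bromination; both free positions of ring A are flanked on each side (C3 between two bromines, C5 between the C4 bromine and the aryloxy group), so the unhindered C4' position para to the ether oxygen should be the preferred site, and the meta C2' bromine slows ring B enough that a Lewis acid is needed but does not redirect the attack.

**Compound list**

1 | dibenzo-p-dioxin (dibenzo[b,e][1,4]dioxine) | c1ccc2Oc3ccccc3Oc2c1 | starting material
2 | 1,2-dibromoethane | BrCCBr | starting material
3 | lithium 2-(2-lithiophenoxy)phenolate (formed in the flask, not isolated) | [Li]c1ccccc1Oc1ccccc1O[Li] | intermediate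
4 | 2-(2-bromophenoxy)phenol | Oc1ccccc1Oc1ccccc1Br | intermediate
5 | bromine | BrBr | starting material
6 | 2,4-dibromo-6-(2-bromophenoxy)phenol | Oc1c(Br)cc(Br)cc1Oc1ccccc1Br | intermediate
7 | iodomethane | CI | starting material
8 | 1,5-dibromo-3-(2-bromophenoxy)-2-methoxybenzene | COc1c(Br)cc(Br)cc1Oc1ccccc1Br | intermediate
9 | 1,5-dibromo-3-(2,4-dibromophenoxy)-2-methoxybenzene | COc1c(Br)cc(Br)cc1Oc1ccc(Br)cc1Br | target

Total step count: 4
Longest linear sequence: 4 steps

**Steps most likely to fail**

1. Step 1. The bromine transfer may be incomplete or undone. The aryllithium can be protonated by the medium before it meets the halogen source, and leftover lithium or DTBB radical anion can reduce the fresh aryl bromide back to the arene. The fallback sets out from 3 and comes back to the route at 6. The solution of 3 would be treated at −78 °C with Me3SiCl (1.05 equiv), which silylates the carbanion much faster than the lithium phenoxide and gives a C–Si bond that no residual reductant touches. Acid work-up should then give 2-[2-(trimethylsilyl)phenoxy]phenol F1. Treating F1 with Br2 (3.1 equiv) in CH2Cl2 at 0 °C → rt should brominate ring A ortho and para to the hydroxyl and replace silicon at C2' by ipso-bromodesilylation, which gives 6 directly and bypasses 4.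

2. Step 4. Substitution on the bromine-deactivated ring B may be slow, and the conditions needed to drive it may let bromine also enter C6' or ring A (loss of site selectivity and over-bromination). The Lewis acid could also strip the methyl ether. The fallback sets out from 8 and comes back at 9. Nitration (HNO3, Ac2O/AcOH, 0 °C) stops after one substitution because the nitro group shuts the molecule down, and it should give 1,5-dibromo-3-(2-bromo-4-nitrophenoxy)-2-methoxybenzene F2, which is easy to purify at this polar stage. Reduction with Fe powder and NH4Cl in EtOH/H2O, which leaves aryl bromides alone, should give 3-bromo-4-(3,5-dibromo-2-methoxyphenoxy)aniline F3. Diazotisation (NaNO2, aqueous HBr, 0 °C) should give 3-bromo-4-(3,5-dibromo-2-methoxyphenoxy)benzenediazonium bromide F4. A Sandmeyer reaction with CuBr in HBr then places bromine exactly where nitrogen stood and gives 9.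

3. Step 2. Bromine uptake may not stop cleanly at two atoms or may spread unevenly over the ortho and para positions, and ipso attack at an occupied position could give a bromodienone, so that mixtures of mono-, di- and tribromo phenols result. The fallback sets out from 4 and comes back at 6, and splits the one-pot reaction into two reagent-controlled brominations. Tetrabutylammonium tribromide (1.0 equiv, CH2Cl2/MeOH, rt) is a para-selective monobrominating agent for phenols and should give 4-bromo-2-(2-bromophenoxy)phenol F5. N-Bromosuccinimide with catalytic diisopropylamine (CH2Cl2, 0 °C), which delivers bromine ortho to a phenolic hydroxyl, should then fill the single free ortho position and give 6.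

**Further compounds**

F1 | step 1 | 2-[2-(trimethylsilyl)phenoxy]phenol | C[Si](C)(C)c1ccccc1Oc1ccccc1O
F2 | step 4 | 1,5-dibromo-3-(2-bromo-4-nitrophenoxy)-2-methoxybenzene | COc1c(Br)cc(Br)cc1Oc1ccc([N+](=O)[O-])cc1Br
F3 | step 4 | 3-bromo-4-(3,5-dibromo-2-methoxyphenoxy)aniline | COc1c(Br)cc(Br)cc1Oc1ccc(N)cc1Br
F4 | step 4 | 3-bromo-4-(3,5-dibromo-2-methoxyphenoxy)benzenediazonium bromide | COc1c(Br)cc(Br)cc1Oc1ccc([N+]#N)cc1Br.[Br-]
F5 | step 2 | 4-bromo-2-(2-bromophenoxy)phenol | Oc1ccc(Br)cc1Oc1ccccc1Br
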